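**Retrosynthetic overview**
- Feature: with the benzene ring numbered C1 (OAc), C2 (OH), C3 (H), C4 (OH), C5 (H), C6 (C17 dienyl chain), the meta oxygens O2 and O4 flanking C3–H are taken as a ketene carbonyl oxygen and an ynol ether oxygen. C5–C6(chain)–C1(OAc) is the backbone of a (2-acetoxyvinyl)ketene, so the three oxygens arrive already differentiated.
- Disconnection 1: O4–H from O4–tBu, an aryl tert-butyl ether that is acid-labile while the O1 acetate is not.
- Disconnection 2 (the only ring formation): the benzene ring from a β-acetoxy α′-diazo enone and tert-butoxyacetylene (bonds C5–C6, C2–C3, C4–C5, C1–C2), by way of a transient cyclobutenone.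
- Diazo enone from a 3-acetoxy-2-alkylacrylic acid, from formylation and enol acetylation of tert-butyl homolinoleate, from Arndt–Eistert homologation of linoleic acid (both Z alkenes are bought and never touched); the ynol ether from tert-butyl vinyl ether.

Key step: step 9

Remark: the enol acetate is carried as the E isomer (acetoxy trans to the acyl carbon) expected from step 4; this geometry is erased on aromatization in step 9, so a minor Z isomer would simply be taken along. Diazomethane is used as a dried ethereal solution.

**Step 1**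
Reactants: 1 linoleic acid
Product: 3 (10Z,13Z)-1-diazononadeca-10,13-dien-2-one, via linoleoyl chloride 2 (not isolated)
Conditions: (COCl)2, cat. DMF, CH2Cl2, 0 °C → rt, evaporate; CH2N2 (3 equiv), Et2O, 0 °C
Reagents that add atoms: diazomethane C=[N+]=[N-]
Why: Vilsmeier-catalysed conversion of the acid into its chloride followed by acylation of diazomethane (first stage of an Arndt–Eistert homologation) should give the diazoketone, the excess diazomethane taking up the HCl and the skipped Z,Z-diene being inert to both reagents.

**Step 2**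
Reactants: 3 (10Z,13Z)-1-diazononadeca-10,13-dien-2-one
Product: 5 tert-butyl (10Z,13Z)-nonadeca-10,13-dienoate, via alkylketene 4 (not isolated)
Conditions: PhCO2Ag (10 mol %), Et3N, t-BuOH, 60 °C, dark
Reagents that add atoms: tert-butanol CC(C)(C)O
Why: Silver-promoted Wolff rearrangement shifts the C17 alkyl group to the diazo carbon and tert-butanol adds to ketene 4, which completes the one-carbon homologation and delivers the acid-labile ester needed in step 5; the remote Z alkenes take no part.

**Step 3**
Reactants: 5 tert-butyl (10Z,13Z)-nonadeca-10,13-dienoate; 6 ethyl formate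
Product: 7 tert-butyl (10Z,13Z)-2-formylnonadeca-10,13-dienoate
Conditions: LiN(iPr)2 (1.15 equiv), THF, −78 °C; 6 (3 equiv), −78 → 0 °C; aq. NH4Cl
Reagents that add atoms: none
Why: Crossed Claisen condensation of the kinetic lithium ester enolate with non-enolizable ethyl formate is driven by deprotonation of the product by the liberated ethoxide; C2 forms as a racemic, enolizable centre that is planarized in step 4, and the bis-allylic C–H bonds are far less acidic than the ester α-C–H.

**Step 4**
Reactants: 7 tert-butyl (10Z,13Z)-2-formylnonadeca-10,13-dienoate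
Product: 8 tert-butyl (2E,10Z,13Z)-2-[(acetyloxy)methylidene]nonadeca-10,13-dienoate
Conditions: Ac2O, Et3N, cat. DMAP, CH2Cl2, 0 °C
Reagents that add atoms: acetic anhydride CC(=O)OC(C)=O
Why: O-acylation of the enol of a β-formyl ester under non-chelating amine conditions should give the enol acetate mainly as the E isomer (acetoxy trans to the ester, extended enolate), and the geometry is in any case erased in step 9.

**Step 5**
Reactants: 8 tert-butyl (2E,10Z,13Z)-2-[(acetyloxy)methylidene]nonadeca-10,13-dienoate
Product: 9 (2E,10Z,13Z)-2-[(acetyloxy)methylidene]nonadeca-10,13-dienoic acid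
Conditions: TFA/CH2Cl2 (1:4), 0 °C → rt; co-evaporation with PhMe
Reagents that add atoms: none
Why: Acidolysis of the tert-butyl ester (E1 loss of isobutene) under anhydrous conditions should leave the conjugated enol acetate and the unactivated Z alkenes untouched.

**Step 6**
Reactants: 9 (2E,10Z,13Z)-2-[(acetyloxy)methylidene]nonadeca-10,13-dienoic acid
Product: 11 (3E,11Z,14Z)-3-[(acetyloxy)methylidene]-1-diazoicosa-11,14-dien-2-one, via acid chloride 10 (not isolated)
Conditions: (COCl)2, cat. DMF, CH2Cl2, 0 °C, evaporate below 25 °C; CH2N2 (3 equiv), Et2O, −10 → 0 °C; N2 purge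
Reagents that add atoms: diazomethane C=[N+]=[N-]
Why: Acylation of diazomethane by the acid chloride should outrun 1,3-dipolar addition to the C=C because that alkene is trisubstituted and carries a β-oxygen donor, the chloride has no α-hydrogen for ketene formation, and excess diazomethane rather than an amine base removes the HCl so that the vinylogous anhydride is not exposed to nucleophiles.

**Step 7**
Reactants: 12 tert-butyl vinyl ether
Product: 14 (Z)-1-bromo-2-tert-butoxyethene, via dibromo ether 13 (not isolated)
Conditions: Br2, pentane, −78 °C; iPr2NEt, −78 °C → rt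
Reagents that add atoms: bromine BrBr
Why: Bromine adds across the electron-rich enol ether and the α-bromo ether then loses HBr through its oxocarbenium ion under the hindered amine (dehydrobromination), which should give the 2-bromovinyl ether mainly as the Z isomer favoured by the cis effect.

**Step 8**
Reactants: 14 (Z)-1-bromo-2-tert-butoxyethene
Product: 16 tert-butoxyacetylene, via sodium alkynide 15 (not isolated)
Conditions: NaNH2 (2.5 equiv), liq. NH3, −33 °C; aq. NH4Cl, pentane, 0 °C; kept and used as a cold solution
Reagents that add atoms: none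
Why: In the Z isomer the vinylic hydrogen on the oxygen-bearing carbon is anti to bromine, so NaNH2 effects anti-elimination of HBr to the alkoxyacetylene, which is held as its sodium alkynide 15 until the cold proton quench.

**Step 9**
Reactants: 11 (3E,11Z,14Z)-3-[(acetyloxy)methylidene]-1-diazoicosa-11,14-dien-2-one; 16 tert-butoxyacetylene
Product: 21 4-tert-butoxy-2-[(8Z,11Z)-heptadeca-8,11-dien-1-yl]-6-hydroxyphenyl acetate, via acetoxyvinylketene 17 (not isolated), via cyclobutenone 18 (not isolated), via dienylketene 19 (not isolated), via cyclohexadienone 20 (not isolated)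
Conditions: hν (Pyrex-filtered medium-pressure Hg lamp, >300 nm), 16 (3 equiv), degassed CH2Cl2, 15 °C; evaporate at ≤20 °C; PhMe, 80 °C
Reagents that add atoms: none
Why: Light expels N2 from 11 and the alkenyl carbon C6 shifts to the diazo carbon C5 (Wolff rearrangement) to give (2-acetoxyvinyl)ketene 17; the polarized ynol ether 16 then adds across the ketene C=C in a [2+2] cycloaddition, its nucleophilic CH terminus (C3) bonding to the ketene carbonyl carbon (C2) and its oxygen-bearing carbon (C4) to C5, which closes the transient four-membered ring of 18. On heating, 18 opens by 4π electrocyclic cleavage of the C2–C5 bond to dienylketene 19, which closes the six-membered ring by thermal 6π electrocyclization between the ketene carbon C2 and the acetoxy-bearing CH (C1), and enolization of dienone 20 gives the arene. The closest known reaction type is the photochemical-Wolff variant of the Danheiser benzannulation of α′-diazo enones with alkoxy- and siloxyalkynes, the β-acetoxy group on the enone being the only new element of the substrate. No stereocenter survives, since the sp3 centres of 18 and 20 are transient and the enol acetate geometry is erased on aromatization. The step needs one regiochemical outcome in the [2+2], which the oxygen-polarized alkyne secures (O4 meta to the new phenol O2, C3 left as CH), and it needs the acetate to stay on O1, for which the E enol acetate (acetoxy pointing outward in the 6π closure), light that the aryl acetate does not absorb, base-free conditions and removal of excess 16 before heating (so that no ketene from its retro-ene cleavage acylates O2) are provided.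

**Step 10**
Reactants: 21 4-tert-butoxy-2-[(8Z,11Z)-heptadeca-8,11-dien-1-yl]-6-hydroxyphenyl acetate
Product: 22 ardisiphenol C, 2-[(8Z,11Z)-heptadeca-8,11-dien-1-yl]-4,6-dihydroxyphenyl acetate
Conditions: TFA, Et3SiH (5 equiv), CH2Cl2, 0 °C
Reagents that add atoms: none
Why: Acidolysis of the aryl tert-butyl ether (SN1 cleavage) should free O4 while the aryl acetate, inert to anhydrous TFA, stays on O1 without base-mediated migration; Et3SiH reduces the tert-butyl cation before it can alkylate the electron-rich ring, and the 1,2-disubstituted Z alkenes are not protonated at 0 °C.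

**Compound list**
1 | linoleic acid, (9Z,12Z)-octadeca-9,12-dienoic acid | CCCCC/C=C\C/C=C\CCCCCCCC(=O)O | starting material
2 | linoleoyl chloride | CCCCC/C=C\C/C=C\CCCCCCCC(=O)Cl | intermediate (not isolated)
3 | (10Z,13Z)-1-diazononadeca-10,13-dien-2-one | CCCCC/C=C\C/C=C\CCCCCCCC(=O)C=[N+]=[N-] | intermediate
4 | (10Z,13Z)-nonadeca-1,10,13-trien-1-one (alkylketene) | CCCCC/C=C\C/C=C\CCCCCCCC=C=O | intermediate (not isolated)
5 | tert-butyl (10Z,13Z)-nonadeca-10,13-dienoate | CCCCC/C=C\C/C=C\CCCCCCCCC(=O)OC(C)(C)C | intermediate
6 | ethyl formate | CCOC=O | starting material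
7 | tert-butyl (10Z,13Z)-2-formylnonadeca-10,13-dienoate (racemic at C2, in equilibrium with its enol) | CCCCC/C=C\C/C=C\CCCCCCCC(C=O)C(=O)OC(C)(C)C | intermediate
8 | tert-butyl (2E,10Z,13Z)-2-[(acetyloxy)methylidene]nonadeca-10,13-dienoate | CC(C)(C)OC(=O)/C(CCCCCCC/C=C\C/C=C\CCCCC)=C/OC(C)=O | intermediate
9 | (2E,10Z,13Z)-2-[(acetyloxy)methylidene]nonadeca-10,13-dienoic acid | OC(=O)/C(CCCCCCC/C=C\C/C=C\CCCCC)=C/OC(C)=O | intermediate
10 | (2E,10Z,13Z)-2-[(acetyloxy)methylidene]nonadeca-10,13-dienoyl chloride | ClC(=O)/C(CCCCCCC/C=C\C/C=C\CCCCC)=C/OC(C)=O | intermediate (not isolated)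
11 | (3E,11Z,14Z)-3-[(acetyloxy)methylidene]-1-diazoicosa-11,14-dien-2-one | O=C(C=[N+]=[N-])/C(CCCCCCC/C=C\C/C=C\CCCCC)=C/OC(C)=O | intermediate
12 | tert-butyl vinyl ether | C=COC(C)(C)C | starting material
13 | 2-(1,2-dibromoethoxy)-2-methylpropane (racemic) | CC(C)(C)OC(Br)CBr | intermediate (not isolated)
14 | (Z)-1-bromo-2-tert-butoxyethene | CC(C)(C)O/C=C\Br | intermediate
15 | sodium 2-tert-butoxyethyn-1-ide | CC(C)(C)OC#[C-].[Na+] | intermediate (not isolated)
16 | tert-butoxyacetylene | CC(C)(C)OC#C | intermediate
17 | (3E,11Z,14Z)-3-[(acetyloxy)methylidene]icosa-1,11,14-trien-1-one (acetoxyvinylketene) | O=C=C/C(CCCCCCC/C=C\C/C=C\CCCCC)=C/OC(C)=O | intermediate (not isolated)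
18 | (1E,10Z,13Z)-2-(2-tert-butoxy-4-oxocyclobut-2-en-1-yl)nonadeca-1,10,13-trien-1-yl acetate (racemic) | CC(=O)O/C=C(\CCCCCCC/C=C\C/C=C\CCCCC)C1C(=O)C=C1OC(C)(C)C | intermediate (not isolated)
19 | (1E,3E)-4-tert-butoxy-2-[(8Z,11Z)-heptadeca-8,11-dien-1-yl]-6-oxohexa-1,3,5-trien-1-yl acetate (dienylketene) | CC(=O)O/C=C(CCCCCCC/C=C\C/C=C\CCCCC)/C=C(OC(C)(C)C)\C=C=O | intermediate (not isolated)
20 | 4-tert-butoxy-2-[(8Z,11Z)-heptadeca-8,11-dien-1-yl]-6-oxocyclohexa-2,4-dien-1-yl acetate (racemic) | CC(=O)OC1C(=O)C=C(OC(C)(C)C)C=C1CCCCCCC/C=C\C/C=C\CCCCC | intermediate (not isolated)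
21 | 4-tert-butoxy-2-[(8Z,11Z)-heptadeca-8,11-dien-1-yl]-6-hydroxyphenyl acetate | CCCCC/C=C\C/C=C\CCCCCCCc1cc(OC(C)(C)C)cc(O)c1OC(C)=O | intermediate
22 | ardisiphenol C, 2-[(8Z,11Z)-heptadeca-8,11-dien-1-yl]-4,6-dihydroxyphenyl acetate | CCCCC/C=C\C/C=C\CCCCCCCc1cc(O)cc(O)c1OC(C)=O | target

**Step count**
Total: 10 steps. Longest linear sequence: 8 steps (steps 1–6, 9, 10); the ynol ether is a two-step side branch (steps 7, 8).

**Steps most likely to fail**

1. Step 9 (key step). In the irradiation stage, photoreactions of the β-acetoxy enone chromophore (E/Z isomerization followed by acyl shift or fragmentation) may outrun the Wolff shift and the capture of the ketene. In the thermal stage, the acetyl group may pass from O1 to the new O2 phenol. The fallback sets out from 11, generates the same vinylketene without light, and comes back at 21. Silver-promoted Wolff rearrangement of 11 in the dark (PhCO2Ag cat., 1,4-dioxane/H2O, ultrasound, rt) with capture of 17 by water should give (3E,11Z,14Z)-3-[(acetyloxy)methylidene]icosa-11,14-dienoic acid F1. (COCl)2 with cat. DMF in CH2Cl2 at 0 °C would convert it into (3E,11Z,14Z)-3-[(acetyloxy)methylidene]icosa-11,14-dienoyl chloride F2. Slow addition of Et3N to F2 and 16 (3 equiv) in CH2Cl2 at 0 °C would form 17 by dehydrochlorination and trap it as cyclobutenone 18. After an aqueous wash and removal of volatiles, heating in PhMe at 80 °C should carry 18 through 19 and 20 to 21.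

2. Step 6. 1,3-Dipolar addition of diazomethane to the acceptor C=C (pyrazoline formation), or attack on the vinylogous anhydride with loss of acetate, may compete with acyl substitution. The fallback sets out from 9 through its chloride 10 (made as in step 6), installs the diazo group by diazo transfer instead of acylation, and comes back at 11. Acyl Negishi coupling of 10 with MeZnCl and Pd(PPh3)4 (zerovalent palladium, cat.) in THF at 0 °C should give (3E,11Z,14Z)-3-[(acetyloxy)methylidene]icosa-11,14-dien-2-one F3. Kinetic deprotonation of its methyl group with LiN(SiMe3)2 in THF at −78 °C and trapping with 2,2,2-trifluoroethyl trifluoroacetate would give (5E,13Z,16Z)-5-[(acetyloxy)methylidene]-1,1,1-trifluorodocosa-13,16-diene-2,4-dione F4. The E geometry holds the enolate away from the acetate during this step. Detrifluoroacetylative diazo transfer (MsN3, Et3N, H2O 1 equiv, MeCN, rt) should then give 11.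

3. Step 10. The expelled tert-butyl cation may alkylate the electron-rich ring (Friedel–Crafts tert-butylation), and acid may promote acetyl migration from O1 to the free O2. The fallback sets out from 21, blocks O2 temporarily, and comes back at 22. Chloroacetic anhydride and pyridine in CH2Cl2 at 0 °C should give 2-(acetyloxy)-5-tert-butoxy-3-[(8Z,11Z)-heptadeca-8,11-dien-1-yl]phenyl chloroacetate F5, whose ring is less nucleophilic and has no free ortho hydroxyl for acyl transfer. TFA with Et3SiH in CH2Cl2 at 0 °C would cleave the tert-butyl ether to 2-(acetyloxy)-3-[(8Z,11Z)-heptadeca-8,11-dien-1-yl]-5-hydroxyphenyl chloroacetate F6. Thiourea with 2,6-lutidine in MeOH/CH2Cl2 at rt should then remove the chloroacetate selectively (S-alkylation, then cyclization) and give 22 with the acetate untouched.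

**Further compounds**
F1 | step 9 | (3E,11Z,14Z)-3-[(acetyloxy)methylidene]icosa-11,14-dienoic acid | OC(=O)C/C(CCCCCCC/C=C\C/C=C\CCCCC)=C/OC(C)=O
F2 | step 9 | (3E,11Z,14Z)-3-[(acetyloxy)methylidene]icosa-11,14-dienoyl chloride | ClC(=O)C/C(CCCCCCC/C=C\C/C=C\CCCCC)=C/OC(C)=O
F3 | step 6 | (3E,11Z,14Z)-3-[(acetyloxy)methylidene]icosa-11,14-dien-2-one | CC(=O)/C(CCCCCCC/C=C\C/C=C\CCCCC)=C/OC(C)=O
F4 | step 6 | (5E,13Z,16Z)-5-[(acetyloxy)methylidene]-1,1,1-trifluorodocosa-13,16-diene-2,4-dione | FC(F)(F)C(=O)CC(=O)/C(CCCCCCC/C=C\C/C=C\CCCCC)=C/OC(C)=O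
F5 | step 10 | 2-(acetyloxy)-5-tert-butoxy-3-[(8Z,11Z)-heptadeca-8,11-dien-1-yl]phenyl chloroacetate | CCCCC/C=C\C/C=C\CCCCCCCc1cc(OC(C)(C)C)cc(OC(=O)CCl)c1OC(C)=O
F6 | step 10 | 2-(acetyloxy)-3-[(8Z,11Z)-heptadeca-8,11-dien-1-yl]-5-hydroxyphenyl chloroacetate | CCCCC/C=C\C/C=C\CCCCCCCc1cc(O)cc(OC(=O)CCl)c1OC(C)=O
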